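Amounts of target and starting material fell together in the earlier runs, and I wanted you to know that before you took over these flasks.

| setting | cedar | alder | birch | larch | dawn | midnight | winter | spring |
|---|---|---|---|---|---|---|---|---|
| starting material | 0.050 M | 0.025 M | 0.10 M | 0.050 M | 0.050 M | 0.050 M (fed, over 8.0 min) | 0.050 M (fed, over 50 s) | 0.050 M (fed, over 8.0 min) |
| reagent | 0.075 M | 0.075 M | 0.075 M | 0.15 M | 0.0750 M | 0.0750 M | 0.0750 M | 0.0750 M |
| temperature | −25 °C | −14 °C | −25 °C | −14 °C | −20 °C | −20 °C | −20 °C |  |
| remark | run made earlier | run made earlier | run made earlier | run made earlier | everything together at the start | all else is in the flask from the start; the feed brings no volume worth counting | all else is in the flask from the start; the feed brings no volume worth counting | the addition at −50 °C, then warmed to −20 °C; the feed brings no volume worth counting |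
| time |  |  |  |  | 12 min | 12 min | 12 min | 12 min |

| run | time / min | target / % | starting material / % |
|---|---|---|---|
| cedar | 3.00 | 22 | 23 |
| cedar | 6.00 | 15 | 12 |
| cedar | 10.0 | 7 | 9 |
| cedar | 12.0 | 6 | 4 |
| alder | 0.833 | 26 | 38 |
| alder | 2.50 | 15 | 22 |
| alder | 5.00 | 6 | 13 |
| alder | 8.00 | 3 | 5 |
| birch | 0.500 | 17 | 65 |
| birch | 1.33 | 17 | 41 |
| birch | 3.00 | 10 | 24 |
| birch | 8.00 | 6 | 11 |
| larch | 0.833 | 31 | 22 |
| larch | 2.50 | 12 | 8 |
| larch | 5.00 | 6 | 7 |
| larch | 8.00 | 2 | 2 |

(readings scatter by 1.5 percentage points)

- the flask that comes out highest in amount of target, in percent of the starting material charged, or "all alike" when all lie within 1.5 percentage points (dawn / midnight / winter / spring / all alike)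
- target at the end, in percent of the starting material charged, dawn
- target at the end, in percent of the starting material charged, midnight
- target at the end, in percent of the starting material charged, winter
- target at the end, in percent of the starting material charged, spring

- the analysis behind the earlier runs scatters by 1.5 percentage points, standard deviation

Summed over its later readings, the cedar run gave 1.12 parts of target per part of starting material. The birch run, with twice cedar's charge, gave 0.457, so I took the ratio to follow the reagent left, which nobody read, as a pre-equilibrium would. The larch run at −14 °C, scaled down to the reagent of the new flasks, gave 0.588. Since −20 °C lies near the middle of those temperatures, I took the geometric mean, 0.812, as my tracking ratio, target over starting material late in a flask.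

So I told you to expect target where starting material remained. I put dawn near cedar's last 4% of starting material, which gave 3.25% of target. Spring, assuming little reaction at −50 °C and a prompt warm-up, had 4.00 min of warm time, and I took 17.5% of starting material from cedar's readings around that age, which gave 14.2% of target. I asked you to read at 12 min and not let a flask stand, since cedar's target fell from 22% at 3.00 min to 6% at 12.0 min.

The forecast named spring highest at 13%, below my figure, with 9% for midnight, 4% for winter and 3.5% for dawn, holding that “the cold feed preserves both reagent and target”.

Spring came out highest at 11.4%, with 7.52% for midnight, 3.83% for winter and 3.63% for dawn.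

    starting material + reagent → isomer of the product (k = 0.0405 M⁻¹ s⁻¹, Ea = 55.0 kJ mol⁻¹)
    starting material + reagent ⇌ target (K = 15.4 M⁻¹, k = 0.307 M⁻¹ s⁻¹, Ea = 50.0 kJ mol⁻¹, ΔH = −33.0 kJ mol⁻¹)
    starting material + target → side product (k = 0.357 M⁻¹ s⁻¹, Ea = 37.0 kJ mol⁻¹)
    (constants at −20 °C)

Spring also ended with more starting material than the other flasks, at 15.1%. The tracking ratio applied to that amount gives 12.3% of target. The neighbour flask like dawn but charged with 0.013 M of starting material ended with 9.07% of it and 87.5% of its reagent, against 58.8% in dawn. Scaled by that reagent, the ratio gives 11.0% of target, against the 9.80% of target that flask held.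

The runs are simulated with constants of no real substance.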